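(The constants used here belong to no real substance; the rest is arithmetic.)

We ask first where the free monomer is heading, and then how far towards that point it gets in the time given.

| flask | free monomer | protic impurity | initiator | time |
|---|---|---|---|---|
| Monday's | 0.50 mM | 0.150 mM | 11 µM | 20 s |
| Wednesday's | 0.50 mM | 0.150 mM | 11 µM | 6.0 s |

    free monomer + initiator → living end + monomer in chains (k1 = 8200 /M/s)
    free monomer + living end → monomer in chains + living end, rate k2*[living end]*[free monomer] (k2 = 3600 /M/s)
    monomer in chains + living end → free monomer + living end, rate k3*[living end] as long as [monomer in chains] is above zero (k3 = 0.34 /s)
    living end → dead end (k4 = 0.021 /s)
    protic impurity + free monomer → quenched substrate (k5 = 8900 /M/s)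

- the average divides the monomer in chains by the number of chains begun, living and dead together
- run time (Monday's): 20 s

- which of the two ends with the longer chains by the average number of monomer units in a chain (chains begun, living or dead) ("neither" if they lie within 10 %) (Monday's / Wednesday's / neither)
- average number of monomer units in a chain (chains begun, living or dead) at the end, Monday's
- average number of monomer units in a chain (chains begun, living or dead) at the end, Wednesday's

At the charge the protic impurity has a half-life of 0.16 s and the initiator one of 0.169 s, both short against even Wednesday's 6.0 s. So we book both as consumed at time zero, which leaves 0.339 mM of free monomer and 11 µM of living ends, each holding one unit. Growth and its reverse balance at the equilibrium monomer concentration c, which is the reverse constant over the growth constant, 0.0944 mM. The gap still to close is therefore 0.245 mM, and it shrinks pseudo-first-order in living ends.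

Holding the living ends at their charge, the growth constant times their concentration times the time gives Monday's an exponent of 0.792. The chain length, one plus the gap per chain begun times the closed fraction, then comes to 13.2.

The weak link is that constant population, since the living ends have a half-life of 33 s and 65.7 % of them survive Monday's time. Summing the decaying living ends over time instead gives 0.647. This is the dose D, the growth constant times the living ends summed over time, and the gap shrinks by exp(−D). Wednesday's dose is 0.223. We commit to 11.6 for Monday's and 5.45 for Wednesday's, so the longer chains are Monday's.

The forecast, holding that “the living ends decay only slowly”, names Monday's, with 11.5 and 5.35, a little below our two figures.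

The simulation gives Monday's, with 11.5 against 5.33. In Monday's, quenching had 100 % of its turnover up to 20 s behind it at 10.0 s, and 35.4 % of the free monomer had reacted at 2.00 s. Monday's growth outran its reverse, with monomer in chains made, net, 2.94 times as fast as used up at 8.09 s and 2.36 times at 20.0 s, while living ends sank to 0.00727 mM by 20.0 s. Monday's dose of 0.647 is a third of the 1.89 its living ends give in full, and at 20.0 s its free monomer stood at 44.6 % of charge, above the 18.9 % that c makes of the charge.

For the neighbour of Monday's charged with 0.85 mM of free monomer we reckon the same dose, 0.647, and a gap of 0.595 mM, and so a length of 26.8. The computed length is 26.6, with 47.9 % of its charged free monomer left.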